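I decide to commit to one number for this flask, the ratio of target to isomer of the product once it stops moving, and I turn the settings one at a time to see what moves it.

all flasks: starting material 20 mM

| charge | reagent | remark | time |
|---|---|---|---|
| dusk | 0.25 equiv | run made earlier |  |
| autumn | 1 equiv | run made earlier |  |
| flask | 0.500 equiv |  | 4.0 d |

| run | time / d | target / % | isomer of the product / % |
|---|---|---|---|
| dusk | 0.417 | 11 | 5 |
| dusk | 1.04 | 13 | 5 |
| dusk | 2.08 | 17 | 6 |
| dusk | 3.00 | 18 | 5 |
| autumn | 0.250 | 26 | 11 |
| autumn | 0.625 | 47 | 17 |
| autumn | 1.25 | 59 | 19 |
| autumn | 3.00 | 65 | 20 |

(standard deviation of a reading: 1.5 percentage points)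

- ratio of target to isomer of the product at 80 min
- ratio of target to isomer of the product at 4.0 d

- the earlier runs were read with a standard deviation of 1.5 percentage points

The reagent comes first. Going from 0.25 equiv to 1 equiv raises the readings of both target and isomer of the product, but the last ratios are 3.60 in the dusk run and 3.25 in the autumn run, and the dusk figure rests on an isomer reading of 5% with a scatter of 1.5 points, so by hand I see no effect of the charge on the ratio beyond that scatter and reckon 3.32 for what I call the end ratio, target over isomer of the product summed over both last readings, the thermodynamic-control end of the selectivity.

Starting material stands at 20 mM in both runs and in this flask, so the readings show nothing about changing it.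

Time comes last. In the autumn run the gap below the end ratio shrinks from 0.956 at 0.250 d to 0.555 at 0.625 d, which reads as a half-life of 0.478 d, a figure with the scatter of those readings in it. Putting that back in, the gap at 3.00 d reckons to 0.0178, less than the first gap, so the last readings can serve as the end and I say 3.32 at 4.0 d. Run backwards, the same half-life gives my own 2.05 at 80 min, though it comes from a run with twice this flask's reagent.

The forecast says 2.2 at 80 min and 3.35 at 4.0 d, reasoning for the early time that “the ratio should be the early kinetic value”.

The flask gives 1.81 at 80 min, below my 2.05, and 3.51 at 4.0 d.

    starting material + reagent → intermediate + by-product (k = 8.78 M⁻¹ h⁻¹)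
    intermediate ⇌ target (K = 8.80, k = 0.365 h⁻¹)
    intermediate ⇌ isomer of the product (K = 2.50, k = 0.206 h⁻¹)

At 40.0 d this flask holds 35.8% target and 10.2% isomer of the product, a ratio of 3.51, and its 3.51 at 4.0 d stands 0.190 above the end ratio of 3.32 that I read from the runs.

For the neighbour charged with 1.20 equiv of reagent, the end ratio gives 3.32 again; the computed ratio there is 3.49, with 71.0% target beside 20.3% isomer of the product.

The runs were generated by integration from invented constants.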